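## Retrosynthetic overview

1. The target is (3R,3'R,6'R)-lutein 3-O-palmitate. The last disconnection is the C10'–C11' single bond of the decaene, giving a C26 (E)-polyenyl iodide (β half, palmitate already in place) and a C13 dienynol (ε half, free 3'-OH). The two are joined in one flask with Me3Al by Zr-catalysed syn-methylalumination followed by Pd/Zn alkenyl–alkenyl coupling.
2. Enabling feature: C10' is the CH terminus of the trisubstituted alkene C9'(C19'H3)=C10', which hangs on the ε ring (C1'–C6') through C7'=C8'. This 2-methylalk-1-enyl unit is the imprint of a syn Me–metal addition to a terminal alkyne C9'≡C10', so the C10' nucleophile, the C19' methyl and the 9'E geometry all arise in the coupling flask from a simpler alkyne.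
3. The C26 iodide comes from Takai iodo-olefination of a C25 aldehyde, itself from Wittig union of a C15 phosphonium salt with the C10 dialdehyde. The C15 unit comes from Stille coupling of an enol triflate with a dienylstannane; the triflate derives from (4R,6R)-actinol, acylated in step 1 so that the palmitate is its own protecting group.
4. The C13 dienynol comes from CBS reduction (3'R) of an enone made by allylic C3' oxidation of the enyne derived from (R)-α-ionone, which maps onto C1'–C10' and supplies 6'R.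
5. Rings: none is built. The β ring (C1–C6) and the ε ring (C1'–C6') both come intact from the chiral pool.

Key step: step 11

Assumption: (4R,6R)-actinol and (R)-α-ionone are taken as commercial enantiopure materials, and the target is read as all-E lutein acylated on the β-ring hydroxyl with the allylic ε-ring hydroxyl free.

## Route

Step 1
Reactants: 1 (4R,6R)-4-hydroxy-2,2,6-trimethylcyclohexan-1-one (actinol); 2 hexadecanoyl chloride (palmitoyl chloride)
Product: 3 (1R,5R)-3,3,5-trimethyl-4-oxocyclohexyl hexadecanoate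
Conditions: pyridine, DMAP (cat.), CH2Cl2, 0 °C → rt
Reagents that add atoms: none
Why: DMAP-catalysed esterification (nucleophilic acyl substitution) of the unhindered secondary alcohol installs the palmitate that the target keeps and that from here on also protects the C3 oxygen, leaving the carbinol stereocentre untouched.

Step 2
Reactants: 3 (1R,5R)-3,3,5-trimethyl-4-oxocyclohexyl hexadecanoate
Product: 4 (1R)-3,5,5-trimethyl-4-[(trifluoromethanesulfonyl)oxy]cyclohex-3-en-1-yl hexadecanoate
Conditions: Tf2O, 2,6-di-tert-butyl-4-methylpyridine, CH2Cl2, 0 °C → rt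
Reagents that add atoms: trifluoromethanesulfonic anhydride, O=S(=O)(OS(=O)(=O)C(F)(F)F)C(F)(F)F
Why: Enol triflate formation by O-sulfonylation of the ketone and loss of its only α-hydrogen should give the tetrasubstituted enol triflate as a single regioisomer, and the non-nucleophilic, non-enolising base leaves the ester and the acyloxy stereocentre alone.

Step 3
Reactants: 5 (E)-3-methylpent-2-en-4-yn-1-ol
Product: 6 (2E,4E)-3-methyl-5-(tributylstannyl)penta-2,4-dien-1-ol
Conditions: Bu3SnH, PdCl2(PPh3)2 (cat.), THF, 0 °C → rt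
Reagents that add atoms: tributyltin hydride, CCCC[SnH](CCCC)CCCC
Why: Palladium-catalysed syn-hydrostannation of the terminal alkyne should place tin on the terminal carbon and give the (E)-alkenylstannane, the minor internal regioisomer being removed by chromatography.

Step 4
Reactants: 4 (1R)-3,5,5-trimethyl-4-[(trifluoromethanesulfonyl)oxy]cyclohex-3-en-1-yl hexadecanoate; 6 (2E,4E)-3-methyl-5-(tributylstannyl)penta-2,4-dien-1-ol
Product: 7 (1R)-4-[(1E,3E)-5-hydroxy-3-methylpenta-1,3-dien-1-yl]-3,5,5-trimethylcyclohex-3-en-1-yl hexadecanoate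
Conditions: Pd2(dba)3 (cat.), AsPh3, NMP, 50 °C
Reagents that add atoms: none
Why: Stille coupling (oxidative addition of the enol triflate to zerovalent palladium, tin-to-palladium transmetalation eased by the weakly bound arsine, reductive elimination) forms the C6–C7 bond with retention of the diene geometry under neutral conditions that tolerate the ester and the free primary alcohol.

Step 5
Reactants: 7 (1R)-4-[(1E,3E)-5-hydroxy-3-methylpenta-1,3-dien-1-yl]-3,5,5-trimethylcyclohex-3-en-1-yl hexadecanoate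
Product: 8 {(2E,4E)-5-[(4R)-4-(hexadecanoyloxy)-2,6,6-trimethylcyclohex-1-en-1-yl]-3-methylpenta-2,4-dien-1-yl}triphenylphosphonium bromide
Conditions: PPh3·HBr, CH2Cl2, rt
Reagents that add atoms: triphenylphosphine hydrobromide, [Br-].[PH+](c1ccccc1)(c1ccccc1)c1ccccc1
Why: Acid-promoted ionisation of the allylic alcohol to a delocalised allylic cation and capture by PPh3 at the unhindered terminus (SN1-type phosphonium salt formation) should give the all-E salt, purified by trituration, in an aprotic solvent that spares the ester.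

Step 6
Reactants: 8 {(2E,4E)-5-[(4R)-4-(hexadecanoyloxy)-2,6,6-trimethylcyclohex-1-en-1-yl]-3-methylpenta-2,4-dien-1-yl}triphenylphosphonium bromide; 9 (2E,4E,6E)-2,7-dimethylocta-2,4,6-trienedial
Product: 11 (2E,4E,6E,8E,10E,12E)-13-[(4R)-4-(hexadecanoyloxy)-2,6,6-trimethylcyclohex-1-en-1-yl]-2,7,11-trimethyltrideca-2,4,6,8,10,12-hexaenal, via phosphonium ylide 10 (not isolated)
Conditions: NaN(SiMe3)2 (1 equiv), THF, −78 °C; added to 9 (2 equiv), THF, −78 → 0 °C; then heptane, reflux
Reagents that add atoms: none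
Why: Wittig olefination of one carbonyl of the dialdehyde (used in excess and more electrophilic than the product) by the semi-stabilised allylic ylide forms C11=C12, and the hindered 11Z isomer formed alongside should isomerise thermally to the all-E aldehyde.

Step 7
Reactants: 11 (2E,4E,6E,8E,10E,12E)-13-[(4R)-4-(hexadecanoyloxy)-2,6,6-trimethylcyclohex-1-en-1-yl]-2,7,11-trimethyltrideca-2,4,6,8,10,12-hexaenal
Product: 12 (1R)-4-[(1E,3E,5E,7E,9E,11E,13E)-14-iodo-3,7,12-trimethyltetradeca-1,3,5,7,9,11,13-heptaen-1-yl]-3,5,5-trimethylcyclohex-3-en-1-yl hexadecanoate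
Conditions: CHI3, CrCl2, THF–dioxane, 0 °C → rt, dark
Reagents that add atoms: iodoform, IC(I)I
Why: Takai olefination, in which the geminal dichromium species made from iodoform and divalent chromium adds to the aldehyde and eliminates with the iodine anti to the bulky polyenyl residue, should give the (E)-iodoalkene that carries C11' while ester and polyene stay inert.

Step 8
Reactants: 13 (3E)-4-[(1R)-2,6,6-trimethylcyclohex-2-en-1-yl]but-3-en-2-one ((R)-α-ionone)
Product: 16 (6R)-6-[(1E)-but-1-en-3-yn-1-yl]-1,5,5-trimethylcyclohex-1-ene, via enol phosphate 14 (not isolated), via lithium acetylide 15 (not isolated)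
Conditions: LiN(iPr)2 (1.05 equiv), THF, −78 °C; ClP(O)(OEt)2, −78 °C → rt; then LiN(iPr)2 (2.3 equiv), THF, −78 → 0 °C; H2O
Reagents that add atoms: none
Why: Kinetic deprotonation of the methyl ketone, O-phosphorylation and base-induced elimination of diethyl phosphate (enol phosphate route to terminal alkynes) convert the acetyl group into the C9'≡C10' alkyne, the low temperature keeping the hindered doubly allylic C6' centre configurationally intact.

Step 9
Reactants: 16 (6R)-6-[(1E)-but-1-en-3-yn-1-yl]-1,5,5-trimethylcyclohex-1-ene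
Product: 17 (4R)-4-[(1E)-but-1-en-3-yn-1-yl]-3,5,5-trimethylcyclohex-2-en-1-one
Conditions: Rh2(cap)4 (dirhodium tetracaprolactamate, 1 mol%), t-BuOOH (70% aq.), ClCH2CH2Cl, 40 °C
Reagents that add atoms: tert-butyl hydroperoxide, CC(C)(C)OO
Why: Radical allylic C–H oxidation, in which tert-butylperoxyl radicals abstract hydrogen from the accessible ring methylene C3' and the allylic peroxide collapses to the enone, should spare the C6'–H that is shielded by the neighbouring quaternary carbon and the C5' methyl, and the base-free medium avoids epimerisation.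

Step 10
Reactants: 17 (4R)-4-[(1E)-but-1-en-3-yn-1-yl]-3,5,5-trimethylcyclohex-2-en-1-one
Product: 18 (1R,4R)-4-[(1E)-but-1-en-3-yn-1-yl]-3,5,5-trimethylcyclohex-2-en-1-ol
Conditions: (S)-2-methyl-CBS-oxazaborolidine (0.2 equiv), catecholborane, toluene, −78 °C; then MeOH, aq. NaOH
Reagents that add atoms: none
Why: Corey–Bakshi–Shibata reduction, with the alkene flank of the enone as the large group, should deliver hydride under catalyst control to the face that gives the (3'R)-alcohol trans to the C6' side chain, and any 3'-epimer is a diastereomer removable by chromatography.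

Step 11
Reactants: 18 (1R,4R)-4-[(1E)-but-1-en-3-yn-1-yl]-3,5,5-trimethylcyclohex-2-en-1-ol; 12 (1R)-4-[(1E,3E,5E,7E,9E,11E,13E)-14-iodo-3,7,12-trimethyltetradeca-1,3,5,7,9,11,13-heptaen-1-yl]-3,5,5-trimethylcyclohex-3-en-1-yl hexadecanoate
Product: 20 (3R,3'R,6'R)-3'-hydroxy-β,ε-caroten-3-yl hexadecanoate (lutein 3-O-palmitate), via alkenylalane 19 (not isolated)
Conditions: 18 (1.2 equiv), Me3Al (3 equiv), Cp2ZrCl2 (0.25 equiv), CH2Cl2, 0 → 23 °C; evaporate volatiles; then 12, ZnCl2 (1 equiv), Pd2(dba)3 (2.5 mol%), P(2-furyl)3 (10 mol%), THF–DMF, 23 °C, dark; aq. NaHCO3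
Reagents that add atoms: trimethylaluminium, C[Al](C)C
Why: Me3Al first masks the hydroxyl of 18 as its dimethylaluminium alkoxide and then, with Cp2ZrCl2, forms a methylzirconocene–aluminate pair that adds methyl and metal syn across the terminal alkyne, methyl to the internal carbon C9' and the metal (passed on to aluminium) to C10', giving the (E)-2-methylalkenylalane 19. After the solvent switch, transmetalation from aluminium through zinc to palladium, oxidative addition of iodide 12 to zerovalent palladium and reductive elimination join C10' to C11' with retention at both alkenes; the closest known reaction type is the one-pot Zr-catalysed methylalumination of terminal enynes followed by Pd/Zn-catalysed Negishi coupling with alkenyl halides. No ring is closed and no stereocentre is created; the one new stereo-element, the 9'E double bond, is fixed by the syn addition, and 11'E is carried over from 12. The step needs regioselectivity (methyl on C9'), which the conjugated terminal enyne secures, and chemoselectivity toward the palmitate, which alkenylalanes and alkenylzincs should not attack at room temperature once excess Me3Al has been evaporated. Because the ester sits on 12 and the free alcohol on 18, the coupling also decides which of the two hydroxyls is acylated and ends the synthesis without a protecting group.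

## Compound list

1 | (4R,6R)-4-hydroxy-2,2,6-trimethylcyclohexan-1-one (actinol) | O[C@@H]1C[C@@H](C)C(=O)C(C)(C)C1 | starting material
2 | hexadecanoyl chloride | CCCCCCCCCCCCCCCC(=O)Cl | starting material
3 | (1R,5R)-3,3,5-trimethyl-4-oxocyclohexyl hexadecanoate | CCCCCCCCCCCCCCCC(=O)O[C@@H]1C[C@@H](C)C(=O)C(C)(C)C1 | intermediate
4 | (1R)-3,5,5-trimethyl-4-[(trifluoromethanesulfonyl)oxy]cyclohex-3-en-1-yl hexadecanoate | CCCCCCCCCCCCCCCC(=O)O[C@@H]1CC(C)=C(OS(=O)(=O)C(F)(F)F)C(C)(C)C1 | intermediate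
5 | (E)-3-methylpent-2-en-4-yn-1-ol | C#C/C(C)=C/CO | starting material
6 | (2E,4E)-3-methyl-5-(tributylstannyl)penta-2,4-dien-1-ol | CCCC[Sn](CCCC)(CCCC)/C=C/C(C)=C/CO | intermediate
7 | (1R)-4-[(1E,3E)-5-hydroxy-3-methylpenta-1,3-dien-1-yl]-3,5,5-trimethylcyclohex-3-en-1-yl hexadecanoate | CCCCCCCCCCCCCCCC(=O)O[C@@H]1CC(C)=C(/C=C/C(C)=C/CO)C(C)(C)C1 | intermediate
8 | {(2E,4E)-5-[(4R)-4-(hexadecanoyloxy)-2,6,6-trimethylcyclohex-1-en-1-yl]-3-methylpenta-2,4-dien-1-yl}triphenylphosphonium bromide | CCCCCCCCCCCCCCCC(=O)O[C@@H]1CC(C)=C(/C=C/C(C)=C/C[P+](c2ccccc2)(c2ccccc2)c2ccccc2)C(C)(C)C1.[Br-] | intermediate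
9 | (2E,4E,6E)-2,7-dimethylocta-2,4,6-trienedial | O=C/C(C)=C/C=C/C=C(C)/C=O | starting material
10 | phosphonium ylide of 8 | CCCCCCCCCCCCCCCC(=O)O[C@@H]1CC(C)=C(/C=C/C(C)=C/[CH-][P+](c2ccccc2)(c2ccccc2)c2ccccc2)C(C)(C)C1 | intermediate
11 | (2E,4E,6E,8E,10E,12E)-13-[(4R)-4-(hexadecanoyloxy)-2,6,6-trimethylcyclohex-1-en-1-yl]-2,7,11-trimethyltrideca-2,4,6,8,10,12-hexaenal | CCCCCCCCCCCCCCCC(=O)O[C@@H]1CC(C)=C(/C=C/C(C)=C/C=C/C(C)=C/C=C/C=C(C)/C=O)C(C)(C)C1 | intermediate
12 | (1R)-4-[(1E,3E,5E,7E,9E,11E,13E)-14-iodo-3,7,12-trimethyltetradeca-1,3,5,7,9,11,13-heptaen-1-yl]-3,5,5-trimethylcyclohex-3-en-1-yl hexadecanoate | CCCCCCCCCCCCCCCC(=O)O[C@@H]1CC(C)=C(/C=C/C(C)=C/C=C/C(C)=C/C=C/C=C(C)/C=C/I)C(C)(C)C1 | intermediate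
13 | (3E)-4-[(1R)-2,6,6-trimethylcyclohex-2-en-1-yl]but-3-en-2-one ((R)-α-ionone) | CC(=O)/C=C/[C@H]1C(C)=CCCC1(C)C | starting material
14 | diethyl (3E)-4-[(1R)-2,6,6-trimethylcyclohex-2-en-1-yl]buta-1,3-dien-2-yl phosphate | C=C(OP(=O)(OCC)OCC)/C=C/[C@H]1C(C)=CCCC1(C)C | intermediate
15 | lithium acetylide of 16 | [Li]C#C/C=C/[C@H]1C(C)=CCCC1(C)C | intermediate
16 | (6R)-6-[(1E)-but-1-en-3-yn-1-yl]-1,5,5-trimethylcyclohex-1-ene | C#C/C=C/[C@H]1C(C)=CCCC1(C)C | intermediate
17 | (4R)-4-[(1E)-but-1-en-3-yn-1-yl]-3,5,5-trimethylcyclohex-2-en-1-one | C#C/C=C/[C@H]1C(C)=CC(=O)CC1(C)C | intermediate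
18 | (1R,4R)-4-[(1E)-but-1-en-3-yn-1-yl]-3,5,5-trimethylcyclohex-2-en-1-ol | C#C/C=C/[C@H]1C(C)=C[C@H](O)CC1(C)C | intermediate
19 | dimethyl{(1E,3E)-4-[(1R,4R)-4-[(dimethylalumanyl)oxy]-2,6,6-trimethylcyclohex-2-en-1-yl]-2-methylbuta-1,3-dien-1-yl}alumane | C[Al](C)/C=C(C)/C=C/[C@H]1C(C)=C[C@H](O[Al](C)C)CC1(C)C | intermediate
20 | (3R,3'R,6'R)-3'-hydroxy-β,ε-caroten-3-yl hexadecanoate (lutein 3-O-palmitate) | CCCCCCCCCCCCCCCC(=O)O[C@@H]1CC(C)=C(/C=C/C(C)=C/C=C/C(C)=C/C=C/C=C(C)/C=C/C=C(C)/C=C/[C@H]2C(C)=C[C@H](O)CC2(C)C)C(C)(C)C1 | target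

## Step count and risks

Total step count: 11. Longest linear sequence: 7 steps (steps 1, 2, 4, 5, 6, 7 and 11, from 1 to 20).

Steps most likely to fail:

**Step 11.** The alkenylalane that carries an aluminium alkoxide may transmetalate slowly or be protonated, and the light- and acid-sensitive polyenyl iodide may decay in the Lewis acidic mixture before it couples. The fallback sets out from 18 and 11 and comes back at 20; it separates the two events and reverses the polarity at the C10'–C11' bond. The methylalumination of 18 is run alone and quenched with I2 (THF, −30 °C) to give the isolable dienyl iodide (1R,4R)-4-[(1E,3E)-4-iodo-3-methylbuta-1,3-dien-1-yl]-3,5,5-trimethylcyclohex-2-en-1-ol F1. Aldehyde 11 is homologated with Cl2CHB(pin), CrCl2 and LiI in THF (boron variant of the Takai olefination) to the C26 (E)-alkenyl pinacol boronate F2. Suzuki–Miyaura coupling of F1 with F2 (Pd(PPh3)4, aq. K3PO4, THF, rt, dark) should then give 20 directly, since the free hydroxyl and the ester both tolerate these conditions.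

**Step 9.** Hydrogen abstraction may occur at the doubly allylic C6'–H instead of C3', or peroxyl radicals may add to the conjugated enyne. The fallback sets out from 13 and comes back at 18; it places the oxygen before the alkyne is made.
- Ketalisation of 13 (ethylene glycol, HC(OEt)3, cat. pyridinium tosylate) gives the dioxolane 2-methyl-2-{(E)-2-[(1R)-2,6,6-trimethylcyclohex-2-en-1-yl]ethenyl}-1,3-dioxolane F3.
- The same allylic oxidation, now on a substrate with only an isolated alkene beside the ring olefin, gives the enone (4R)-3,5,5-trimethyl-4-[(E)-2-(2-methyl-1,3-dioxolan-2-yl)ethenyl]cyclohex-2-en-1-one F4.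
- CBS reduction as in step 10 gives the alcohol (1R,4R)-3,5,5-trimethyl-4-[(E)-2-(2-methyl-1,3-dioxolan-2-yl)ethenyl]cyclohex-2-en-1-ol F5.
- Silylation (TBSCl, imidazole, DMF) gives the silyl ether tert-butyldimethyl{[(1R,4R)-3,5,5-trimethyl-4-[(E)-2-(2-methyl-1,3-dioxolan-2-yl)ethenyl]cyclohex-2-en-1-yl]oxy}silane F6.
- Mild hydrolysis (pyridinium tosylate, acetone–water) frees the methyl ketone (3E)-4-[(1R,4R)-4-(tert-butyldimethylsilyloxy)-2,6,6-trimethylcyclohex-2-en-1-yl]but-3-en-2-one F7.
- The enol phosphate sequence of step 8 gives the silylated enyne {[(1R,4R)-4-[(1E)-but-1-en-3-yn-1-yl]-3,5,5-trimethylcyclohex-2-en-1-yl]oxy}(tert-butyl)dimethylsilane F8.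
- Bu4NF in THF returns 18.

**Step 7.** The geminal dichromium reagent may add sluggishly to the long, electron-rich polyenal, giving incomplete conversion, erosion of E-selectivity and loss of the iodide on isolation. The fallback sets out from 11 and comes back at 12; it builds C11' as an alkyne carbon and sets the geometry by hydrometalation. Me3SiC(Li)N2 (THF, −78 → 0 °C, Colvin rearrangement) converts 11 into the terminal polyenyne (1R)-3,5,5-trimethyl-4-[(1E,3E,5E,7E,9E,11E)-3,7,12-trimethyltetradeca-1,3,5,7,9,11-hexaen-13-yn-1-yl]cyclohex-3-en-1-yl hexadecanoate F9. Syn-hydrozirconation with Cp2Zr(H)Cl (THF, rt) and iodinolysis (I2, −78 °C) should then give 12 with the E geometry fixed by the syn addition.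

## Further compounds

F1 | step 11 | (1R,4R)-4-[(1E,3E)-4-iodo-3-methylbuta-1,3-dien-1-yl]-3,5,5-trimethylcyclohex-2-en-1-ol | I/C=C(C)/C=C/[C@H]1C(C)=C[C@H](O)CC1(C)C
F2 | step 11 | (1R)-3,5,5-trimethyl-4-[(1E,3E,5E,7E,9E,11E,13E)-3,7,12-trimethyl-14-(4,4,5,5-tetramethyl-1,3,2-dioxaborolan-2-yl)tetradeca-1,3,5,7,9,11,13-heptaen-1-yl]cyclohex-3-en-1-yl hexadecanoate | CCCCCCCCCCCCCCCC(=O)O[C@@H]1CC(C)=C(/C=C/C(C)=C/C=C/C(C)=C/C=C/C=C(C)/C=C/B2OC(C)(C)C(C)(C)O2)C(C)(C)C1
F3 | step 9 | 2-methyl-2-{(E)-2-[(1R)-2,6,6-trimethylcyclohex-2-en-1-yl]ethenyl}-1,3-dioxolane | CC1(/C=C/[C@H]2C(C)=CCCC2(C)C)OCCO1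
F4 | step 9 | (4R)-3,5,5-trimethyl-4-[(E)-2-(2-methyl-1,3-dioxolan-2-yl)ethenyl]cyclohex-2-en-1-one | CC1(/C=C/[C@H]2C(C)=CC(=O)CC2(C)C)OCCO1
F5 | step 9 | (1R,4R)-3,5,5-trimethyl-4-[(E)-2-(2-methyl-1,3-dioxolan-2-yl)ethenyl]cyclohex-2-en-1-ol | CC1(/C=C/[C@H]2C(C)=C[C@H](O)CC2(C)C)OCCO1
F6 | step 9 | tert-butyldimethyl{[(1R,4R)-3,5,5-trimethyl-4-[(E)-2-(2-methyl-1,3-dioxolan-2-yl)ethenyl]cyclohex-2-en-1-yl]oxy}silane | CC1(/C=C/[C@H]2C(C)=C[C@H](O[Si](C)(C)C(C)(C)C)CC2(C)C)OCCO1
F7 | step 9 | (3E)-4-[(1R,4R)-4-(tert-butyldimethylsilyloxy)-2,6,6-trimethylcyclohex-2-en-1-yl]but-3-en-2-one | CC(=O)/C=C/[C@H]1C(C)=C[C@H](O[Si](C)(C)C(C)(C)C)CC1(C)C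
F8 | step 9 | {[(1R,4R)-4-[(1E)-but-1-en-3-yn-1-yl]-3,5,5-trimethylcyclohex-2-en-1-yl]oxy}(tert-butyl)dimethylsilane | C#C/C=C/[C@H]1C(C)=C[C@H](O[Si](C)(C)C(C)(C)C)CC1(C)C
F9 | step 7 | (1R)-3,5,5-trimethyl-4-[(1E,3E,5E,7E,9E,11E)-3,7,12-trimethyltetradeca-1,3,5,7,9,11-hexaen-13-yn-1-yl]cyclohex-3-en-1-yl hexadecanoate | CCCCCCCCCCCCCCCC(=O)O[C@@H]1CC(C)=C(/C=C/C(C)=C/C=C/C(C)=C/C=C/C=C(C)/C#C)C(C)(C)C1
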